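**Plan**

1. Retrosynthetic cuts, in order: the C12–C13 CH2–CH2 bond of the 19-(furan-2-yl)nonadeca-5,7-diynoyl chain; the C6–C7 C(sp)–C(sp) bond of that diyne; the ester C–O bond; the C5–C6 C(sp)–C(sp) bond of the undecadiynyl chain; the alkyne–CH2 and furan C2–CH2 bonds.
2. Forward: furan is lithiated and alkylated, the chloride is exchanged for ethynyl, and a Cadiot–Chodkiewicz coupling gives the furyl diynol. Esterification with hex-5-ynoic acid, a second Cadiot–Chodkiewicz coupling with a bromohexynol and an Appel reaction give a primary bromide that already holds both diynes, the ester and one furan.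
3. The chain is completed last: 2-(hept-6-enyl)furan, from a nickel-catalysed Kumada coupling of 2-bromofuran with hept-6-enylmagnesium bromide, is hydroborated and its B-alkyl group is cross-coupled with that bromide (sp3–sp3 Suzuki–Miyaura).
4. Enabling feature: C12 and C13 are unbranched methylene carbons inside the undecamethylene tether C9–C19, four atoms from the C5–C8 diyne and seven from the furan ring. One can therefore be a primary bromide and the other the terminus of a vinyl group. The four triple bonds forbid any olefination–hydrogenation tactic, so the bond is made directly.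
5. Rings and stereochemistry: the two furan rings are bought as furan and 2-bromofuran and no ring is formed. The target has no stereocentre and no stereogenic double bond, so nothing has to be set.

Key step: step 10

Remark: furan, 1-bromo-4-chlorobutane, lithium acetylide–ethylenediamine complex, pent-4-yn-1-ol, hex-5-ynoic acid, hex-5-yn-1-ol, 7-bromohept-1-ene and 2-bromofuran are taken as catalogue compounds; all diyne intermediates are handled cold and shielded from light.

**Route**

Step 1
Reactants: 1 furan; 2 1-bromo-4-chlorobutane
Product: 4 2-(4-chlorobutyl)furan, via 2-furyllithium 3 (not isolated)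
Conditions: n-BuLi, THF, −78 to 0 °C; then 2, −78 °C to rt
Reagents that add atoms: n-butyllithium, [Li]CCCC (supplies the lithium of 3 only; none of its atoms stay in 4)
Why: Furan is lithiated at C2, its most acidic C–H, and the 2-furyllithium displaces bromide much faster than chloride in an SN2 alkylation of a heteroaryllithium, so the chloride end should survive for step 2.

Step 2
Reactants: 4 2-(4-chlorobutyl)furan; 5 lithium acetylide–ethylenediamine complex
Product: 6 2-(hex-5-yn-1-yl)furan
Conditions: DMSO, NaI (cat.), 0 °C to rt
Reagents that add atoms: none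
Why: SN2 alkylation of an acetylide by a primary alkyl chloride in a dipolar aprotic solvent should install the terminal alkyne, since the 2-alkylfuran carries no proton acidic enough to interfere.

Step 3
Reactants: 7 pent-4-yn-1-ol
Product: 8 5-bromopent-4-yn-1-ol
Conditions: NBS, AgNO3 (cat.), acetone, rt, dark
Reagents that add atoms: N-bromosuccinimide, O=C1CCC(=O)N1Br
Why: Silver(I)-catalysed electrophilic bromination of the terminal alkyne C–H with NBS should give the 1-bromoalkyne without touching the alcohol; the halogen is placed on the furan-free partner because NBS would attack a furan ring.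

Step 4
Reactants: 6 2-(hex-5-yn-1-yl)furan; 8 5-bromopent-4-yn-1-ol
Product: 9 11-(furan-2-yl)undeca-4,6-diyn-1-ol
Conditions: CuCl (cat.), NH2OH·HCl, 30% aq. n-BuNH2, Et2O, 0 °C
Reagents that add atoms: none
Why: Cadiot–Chodkiewicz coupling of the copper(I) acetylide of 6 with bromoalkyne 8 should give the unsymmetrical 1,3-diyne, with hydroxylamine keeping copper in the +1 state to suppress oxidative homocoupling and with the free hydroxyl and the furan tolerated.

Step 5
Reactants: 9 11-(furan-2-yl)undeca-4,6-diyn-1-ol; 10 hex-5-ynoic acid
Product: 11 11-(furan-2-yl)undeca-4,6-diyn-1-yl hex-5-ynoate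
Conditions: DCC, DMAP (cat.), CH2Cl2, 0 °C to rt
Reagents that add atoms: none
Why: Steglich esterification (carbodiimide activation, DMAP acyl transfer) runs under neutral conditions that the acid-sensitive furan, the diyne and the terminal alkyne should all survive.

Step 6
Reactants: 12 hex-5-yn-1-ol
Product: 13 6-bromohex-5-yn-1-ol
Conditions: NBS, AgNO3 (cat.), acetone, rt, dark
Reagents that add atoms: N-bromosuccinimide, O=C1CCC(=O)N1Br
Why: The same silver(I)-catalysed alkyne C–H bromination as in step 3 should give the second 1-bromoalkyne, again on a furan-free partner.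

Step 7
Reactants: 11 11-(furan-2-yl)undeca-4,6-diyn-1-yl hex-5-ynoate; 13 6-bromohex-5-yn-1-ol
Product: 14 11-(furan-2-yl)undeca-4,6-diyn-1-yl 12-hydroxydodeca-5,7-diynoate
Conditions: CuCl (cat.), NH2OH·HCl, 30% aq. n-BuNH2, Et2O, 0 °C, short reaction time
Reagents that add atoms: none
Why: In this second Cadiot–Chodkiewicz coupling only the terminal alkyne of 11 can form a copper acetylide, the internal diyne is inert, and the unactivated ester should survive brief contact with cold aqueous butylamine.

Step 8
Reactants: 14 11-(furan-2-yl)undeca-4,6-diyn-1-yl 12-hydroxydodeca-5,7-diynoate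
Product: 15 11-(furan-2-yl)undeca-4,6-diyn-1-yl 12-bromododeca-5,7-diynoate
Conditions: CBr4, PPh3, CH2Cl2, 0 °C
Reagents that add atoms: carbon tetrabromide, BrC(Br)(Br)Br
Why: The Appel reaction converts the primary alcohol into the primary bromide by SN2 displacement of an alkoxyphosphonium ion under near-neutral conditions that ester, diynes and furan should tolerate.

Step 9
Reactants: 16 7-bromohept-1-ene; 17 2-bromofuran
Product: 19 2-(hept-6-en-1-yl)furan, via hept-6-en-1-ylmagnesium bromide 18 (not isolated)
Conditions: 16, Mg turnings, THF, rt to 40 °C; then 17, NiCl2(dppp) (2 mol%), THF, 0 °C to rt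
Reagents that add atoms: magnesium, [Mg] (supplies the magnesium of 18 only; none of its atoms stay in 19)
Why: In this Kumada–Tamao–Corriu coupling nickel(0)/dppp should insert into the C2–Br bond of 2-bromofuran, the primary alkyl Grignard 18 transmetalates and reductive elimination from the cis-chelated nickel complex outruns β-hydride elimination, while the remote terminal alkene takes no part.

Step 10
Reactants: 19 2-(hept-6-en-1-yl)furan; 15 11-(furan-2-yl)undeca-4,6-diyn-1-yl 12-bromododeca-5,7-diynoate
Product: 21 11-(furan-2-yl)undeca-4,6-diyn-1-yl 19-(furan-2-yl)nonadeca-5,7-diynoate, via B-alkyl-9-BBN 20 (not isolated)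
Conditions: 19 (1.3 equiv), 9-BBN-H (1.2 equiv), THF, 0 °C to rt; then 15 (1.0 equiv), Pd(OAc)2 (4 mol%), PCy3 (8 mol%), K3PO4·H2O (1.2 equiv), THF, rt, dark
Reagents that add atoms: 9-borabicyclo[3.3.1]nonane, B1C2CCCC1CCC2 (supplies the boron and the bicyclic ligand of 20 only; none of its atoms stay in 21)
Why: 9-BBN adds its B–H bond across the terminal vinyl group of 19 with anti-Markovnikov regiochemistry, which makes the former alkene terminus a nucleophilic B-alkyl carbon on the diyne-free fragment; Pd(0)/PCy3 then inserts into the primary C–Br bond of 15 by an SN2-type two-electron oxidative addition, the base-activated borate of 20 transfers its primary alkyl group to palladium, and reductive elimination forms the CH2–CH2 bond. The closest known reaction type is the room-temperature B-alkyl Suzuki–Miyaura coupling of unactivated primary alkyl bromides bearing β-hydrogens with alkyl-9-BBN reagents under palladium/trialkylphosphine catalysis. No ring is closed and no stereocentre is formed. The step needs cross-coupling to outrun β-hydride elimination and 5-exo-dig insertion of the C7≡C8 triple bond into the alkylpalladium, and it needs the four alkynes, the ester and both furans to stay untouched. The bulky, electron-rich PCy3 keeps the alkylpalladium bromide coordinatively saturated, both partners are unhindered primary centres, the polar oxidative addition avoids a hex-5-ynyl radical that would cyclise, the base is only hydrated K3PO4 at room temperature, and the hydroboration is completed with a slight excess of 19 before 15 is added, so no B–H bond meets a diyne.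

**Compound list**

1 | furan | c1ccoc1 | starting material
2 | 1-bromo-4-chlorobutane | ClCCCCBr | starting material
3 | 2-furyllithium | [Li]c1ccco1 | intermediate
4 | 2-(4-chlorobutyl)furan | ClCCCCc1ccco1 | intermediate
5 | lithium acetylide–ethylenediamine complex | [Li+].[C-]#C.NCCN | starting material
6 | 2-(hex-5-yn-1-yl)furan | C#CCCCCc1ccco1 | intermediate
7 | pent-4-yn-1-ol | C#CCCCO | starting material
8 | 5-bromopent-4-yn-1-ol | BrC#CCCCO | intermediate
9 | 11-(furan-2-yl)undeca-4,6-diyn-1-ol | OCCCC#CC#CCCCCc1ccco1 | intermediate
10 | hex-5-ynoic acid | C#CCCCC(=O)O | starting material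
11 | 11-(furan-2-yl)undeca-4,6-diyn-1-yl hex-5-ynoate | C#CCCCC(=O)OCCCC#CC#CCCCCc1ccco1 | intermediate
12 | hex-5-yn-1-ol | C#CCCCCO | starting material
13 | 6-bromohex-5-yn-1-ol | BrC#CCCCCO | intermediate
14 | 11-(furan-2-yl)undeca-4,6-diyn-1-yl 12-hydroxydodeca-5,7-diynoate | OCCCCC#CC#CCCCC(=O)OCCCC#CC#CCCCCc1ccco1 | intermediate
15 | 11-(furan-2-yl)undeca-4,6-diyn-1-yl 12-bromododeca-5,7-diynoate | BrCCCCC#CC#CCCCC(=O)OCCCC#CC#CCCCCc1ccco1 | intermediate
16 | 7-bromohept-1-ene | C=CCCCCCBr | starting material
17 | 2-bromofuran | Brc1ccco1 | starting material
18 | hept-6-en-1-ylmagnesium bromide | C=CCCCCC[Mg]Br | intermediate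
19 | 2-(hept-6-en-1-yl)furan | C=CCCCCCc1ccco1 | intermediate
20 | 9-[7-(furan-2-yl)heptyl]-9-borabicyclo[3.3.1]nonane | C1CCC2CCCC1B2CCCCCCCc1ccco1 | intermediate
21 | 11-(furan-2-yl)undeca-4,6-diyn-1-yl 19-(furan-2-yl)nonadeca-5,7-diynoate | O=C(CCCC#CC#CCCCCCCCCCCCc1ccco1)OCCCC#CC#CCCCCc1ccco1 | target

**Step count**

Total steps: 10. Longest linear sequence: 7 steps (steps 1, 2, 4, 5, 7, 8, 10, from furan).

**Steps most likely to fail**

1. Step 10. The alkylpalladium bromide formed from 15 may be diverted before transmetalation, by β-hydride elimination or by 5-exo-dig insertion of the neighbouring C7≡C8 triple bond. Palladium(0) may also oligomerise the diynes, and protodeboronation of 20 would stall the coupling. Fallback (sets out from 1 and 11, comes back at 21): the C19 chain is assembled before any diyne exists, so no sp3–sp3 coupling is needed. Furan 1 is lithiated as in step 1 and the 2-furyllithium 3 so obtained is alkylated with an excess of 1,11-dibromoundecane to give 2-(11-bromoundecyl)furan F1. Displacement of its bromide with 5 in DMSO gives 2-(tridec-12-yn-1-yl)furan F2. A Glaser–Hay oxidative heterocoupling (CuCl, TMEDA, O2, acetone, rt) of 11 with a three- to fivefold excess of F2 should then give 21 directly, the excess favouring the mixed diyne.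

2. Step 7. Aminolysis of the ester by butylamine and copper-mediated homocoupling of either alkyne may compete with the cross-coupling, and the polar hydroxy diyne products may be hard to separate. Fallback (sets out from 10 and 9, comes back at 21): the acid-side diyne is built on the free acid before the ester exists, with a chloride as latent leaving group. 6-Chlorohex-1-yne is brominated (NBS, AgNO3 cat., acetone) to 1-bromo-6-chlorohex-1-yne F3. Cadiot–Chodkiewicz coupling of F3 with 10 (CuCl, NH2OH·HCl, aq. n-BuNH2, 0 °C) gives 12-chlorododeca-5,7-diynoic acid F4. Steglich esterification of F4 with 9 (DCC, DMAP) gives 11-(furan-2-yl)undeca-4,6-diyn-1-yl 12-chlorododeca-5,7-diynoate F5. Finkelstein exchange (NaI, acetone, reflux) gives 11-(furan-2-yl)undeca-4,6-diyn-1-yl 12-iodododeca-5,7-diynoate F6, which takes the place of 15 in the coupling with 20 under the conditions of step 10 and so should give 21.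

3. Step 2. Displacement of the primary chloride by the strongly basic, unprotected acetylide may be slow and may lose ground to E2 elimination or to base-induced degradation in DMSO. Fallback (sets out from 4, comes back at 6): the leaving group is activated and the acetylide is capped. Finkelstein exchange of 4 (NaI, acetone, reflux) gives 2-(4-iodobutyl)furan F7. Alkylation of commercial lithium (trimethylsilyl)acetylide with F7 (THF/DMPU, −78 °C to rt) gives trimethyl[6-(furan-2-yl)hex-1-yn-1-yl]silane F8. Methanolysis of the C–Si bond (K2CO3 cat., MeOH, rt) should give 6.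

**Further compounds**

F1 | step 10 | 2-(11-bromoundecyl)furan | BrCCCCCCCCCCCc1ccco1
F2 | step 10 | 2-(tridec-12-yn-1-yl)furan | C#CCCCCCCCCCCCc1ccco1
F3 | step 7 | 1-bromo-6-chlorohex-1-yne | ClCCCCC#CBr
F4 | step 7 | 12-chlorododeca-5,7-diynoic acid | ClCCCCC#CC#CCCCC(=O)O
F5 | step 7 | 11-(furan-2-yl)undeca-4,6-diyn-1-yl 12-chlorododeca-5,7-diynoate | ClCCCCC#CC#CCCCC(=O)OCCCC#CC#CCCCCc1ccco1
F6 | step 7 | 11-(furan-2-yl)undeca-4,6-diyn-1-yl 12-iodododeca-5,7-diynoate | ICCCCC#CC#CCCCC(=O)OCCCC#CC#CCCCCc1ccco1
F7 | step 2 | 2-(4-iodobutyl)furan | ICCCCc1ccco1
F8 | step 2 | trimethyl[6-(furan-2-yl)hex-1-yn-1-yl]silane | C[Si](C)(C)C#CCCCCc1ccco1
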